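**Retrosynthetic overview**
1. Target (C1 acyl bridgehead, C5 bridgehead, C9 bridging C=O, C7 prenyl CH, C8 quaternary) ⇒ acyclic, enolised triacyl dioxinone. Both carbocycles are cut: C1–C8 (ring 2 = C1–C9–C5–C6–C7–C8) and C4–C5 (ring 1 = C1–C2–C3–C4–C5–C9). Forward, ring 2 closes first and ring 1 second, in the same flask.
2. C1–C8: 6-exo addition of the C1 enol to an exocyclic methylene on C8; the methylene is the masked C8 methyl and makes the two C8 substituents sterically different. C4–C5: C-acylation by the acylketene released from the dioxinone.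
3. Triacyl dioxinone ⇒ C1–C10 acylation with (R)-2-methylbutanoyl chloride of a keto-dioxinone that already carries the C5–C8 chain.
4. C5–C6 ⇒ keto-dioxinone dianion + primary triflate of a C20 alcohol (C6–C7–C8 with both side chains).
5. C20 alcohol ⇒ deconjugative Evans α-prenylation of an N-farnesoyl oxazolidinone (sets C7; the farnesyl C3 methyl becomes the methylene) ⇐ farnesoic acid ⇐ farnesol.

Assumption: the two purchased materials that carry stereochemical information are taken as isomerically pure, and positions C1–C10 are labelled as in the bicyclo[3.3.1]nonane target throughout.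

**Route**

Step 1
Reactants: 1 (2E,6E)-farnesol
Product: 2 (2E,6E)-farnesal
Conditions: MnO2 (15 equiv), CH2Cl2, rt
Reagents that add atoms: none
Why: Allylic alcohol oxidation with MnO2 is selective for the allylic primary alcohol and leaves the three trisubstituted alkenes and the (2E) geometry untouched.

Step 2
Reactants: 2 (2E,6E)-farnesal
Product: 3 (2E,6E)-farnesoic acid
Conditions: NaClO2, NaH2PO4, 2-methyl-2-butene, t-BuOH/H2O, 0 °C to rt
Reagents that add atoms: sodium chlorite, [Na+].[O-]Cl=O
Why: Pinnick oxidation takes the enal to the acid under buffered conditions while 2-methyl-2-butene traps the HOCl that would otherwise attack the electron-rich alkenes.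

Step 3
Reactants: 3 (2E,6E)-farnesoic acid; 4 (R)-4-benzyl-1,3-oxazolidin-2-one
Product: 6 (4R)-4-benzyl-3-[(2E,6E)-3,7,11-trimethyldodeca-2,6,10-trienoyl]-1,3-oxazolidin-2-one, via farnesoic pivalic anhydride 5 (not isolated)
Conditions: t-BuCOCl, Et3N, THF, −20 °C; then LiCl, 4, −20 °C to rt
Reagents that add atoms: none
Why: N-Acylation of the Evans oxazolidinone through the mixed pivalic anhydride needs only Et3N/LiCl, so the (2E)-enoyl geometry, which later fixes the site of γ-deprotonation, is not disturbed.

Step 4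
Reactants: 6 N-farnesoyl oxazolidinone; 7 prenyl bromide (1-bromo-3-methylbut-2-ene)
Product: 8 (4R)-4-benzyl-3-[(2R,6E)-7,11-dimethyl-3-methylidene-2-(3-methylbut-2-en-1-yl)dodeca-6,10-dienoyl]-1,3-oxazolidin-2-one
Conditions: NaN(SiMe3)2 (1.1 equiv), THF, −78 °C; then 7 (3 equiv), −78 to −40 °C
Reagents that add atoms: none
Why: Deconjugative Evans alkylation, in which NaN(SiMe3)2 removes a hydrogen from the C8 methyl group that lies cis to the carbonyl, the sodium-chelated (Z)-dienolate takes the prenyl group at the α-carbon on the face away from the benzyl group to set C7 as (R), and the former methyl is left as the exocyclic methylene.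

Step 5
Reactants: 8 α-prenylated imide
Product: 9 (2R,6E)-7,11-dimethyl-3-methylidene-2-(3-methylbut-2-en-1-yl)dodeca-6,10-dien-1-ol
Conditions: LiBH4, H2O (1 equiv), Et2O, 0 °C
Reagents that add atoms: none
Why: Reductive removal of the auxiliary with LiBH4 gives the primary alcohol without epimerising C7, since hydride conditions do not enolise the imide, and returns the oxazolidinone.

Step 6
Reactants: 10 2,2,6-trimethyl-4H-1,3-dioxin-4-one; 11 acetyl chloride
Product: 12 2,2-dimethyl-6-(2-oxopropyl)-4H-1,3-dioxin-4-one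
Conditions: 10 (2 equiv), LiN(SiMe3)2 (2 equiv), THF, −78 °C; then 11 (1 equiv), −78 °C
Reagents that add atoms: none
Why: Vinylogous Claisen acylation of the lithium dienolate of 10 at its γ-carbon gives the keto-dioxinone, the second equivalent of dienolate being consumed by the more acidic product.

Step 7
Reactants: 9 C20 alcohol; 12 keto-dioxinone
Product: 14 6-[(5R,9E)-10,14-dimethyl-6-methylidene-5-(3-methylbut-2-en-1-yl)-2-oxopentadeca-9,13-dien-1-yl]-2,2-dimethyl-4H-1,3-dioxin-4-one, via primary triflate 13 (not isolated)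
Conditions: 9, (CF3SO2)2O, 2,6-lutidine, CH2Cl2, −78 °C; then into the dianion of 12 [12 (2 equiv), LiN(i-Pr)2 (4.2 equiv), THF, −78 to 0 °C], DMPU, −78 to −20 °C; then cold 1 M HCl
Reagents that add atoms: none
Why: Weiler-type dianion alkylation, in which the dianion of 12 attacks the primary triflate by SN2 through its terminal, most basic carbon to make the C5–C6 bond, the dioxinone carbonyl being shielded as part of the vinylogous enolate and C7 being untouched.

Step 8
Reactants: 14 alkylated keto-dioxinone; 15 (R)-2-methylbutanoic acid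
Product: 17 2,2-dimethyl-6-[(3R,9R,13E)-3,14,18-trimethyl-10-methylidene-9-(3-methylbut-2-en-1-yl)-4,6-dioxononadeca-13,17-dien-5-yl]-4H-1,3-dioxin-4-one, via (R)-2-methylbutanoyl chloride 16 (not isolated)
Conditions: 15, (COCl)2, DMF (cat.), CH2Cl2, 0 °C to rt, evaporate; then 14, MgCl2, pyridine, CH2Cl2, 0 °C
Reagents that add atoms: none
Why: Magnesium-mediated soft enolisation and C-acylation (Rathke-type acylation of a vinylogous β-keto ester) puts the (R)-2-methylbutanoyl group on C1 with pyridine as the only base, mild enough to keep the α-stereocentre of the acid chloride, and gives the enolised triacylmethane whose C1 needs no defined configuration.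

Step 9
Reactants: 17 enolised triacyl dioxinone
Product: 20 (1R,5R,7S,8R)-8-[(3E)-4,8-dimethylnona-3,7-dien-1-yl]-4-hydroxy-8-methyl-7-(3-methylbut-2-en-1-yl)-1-[(2R)-2-methylbutanoyl]bicyclo[3.3.1]non-3-ene-2,9-dione (CNP0158147.2), via monocyclic dioxinone 18 (not isolated), via acylketene 19 (not isolated)
Conditions: [(2-biphenylyl)(t-Bu)2P]AuCl (5 mol %), AgOSO2CF3 (5 mol %), 4 Å MS, toluene (0.01 M), 55 °C; then 2,6-lutidine (0.2 equiv), 110 °C
Reagents that add atoms: none
Why: Proposed new method: a cationic monovalent gold catalyst activates the 1,1-disubstituted alkene and the C1 carbon of the hydrogen-bonded C9/C10 enol attacks its substituted end through a 6-exo chair (Conia-ene-type hydroalkylation, closest known reaction being the gold-catalysed intramolecular addition of β-dicarbonyl compounds to unactivated alkenes), with prenyl and homogeranyl equatorial, the methylene (the new methyl) axial and the unchelated dioxinone axial on C1, which sets C8 and C1 relative to C7 and closes ring 2; heating then expels acetone by retro-[4+2] and the acylketene, held axial, C-acylates the C9 enol at C5 (closest known reaction being the thermolysis of diketo-dioxinones and intramolecular trapping of the acylketene), which closes ring 1 and fixes C5, any O-acylated enol lactone reverting to the ketene at this temperature.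

**Compound list**
1 | (2E,6E)-farnesol | OC/C=C(\C)CC/C=C(\C)CCC=C(C)C | starting material
2 | (2E,6E)-farnesal | O=C/C=C(\C)CC/C=C(\C)CCC=C(C)C | intermediate
3 | (2E,6E)-farnesoic acid | OC(=O)/C=C(\C)CC/C=C(\C)CCC=C(C)C | intermediate
4 | (R)-4-benzyl-1,3-oxazolidin-2-one | O=C1N[C@H](Cc2ccccc2)CO1 | starting material
5 | (2E,6E)-farnesoic pivalic anhydride | CC(C)(C)C(=O)OC(=O)/C=C(\C)CC/C=C(\C)CCC=C(C)C | intermediate
6 | (4R)-4-benzyl-3-[(2E,6E)-3,7,11-trimethyldodeca-2,6,10-trienoyl]-1,3-oxazolidin-2-one | O=C(/C=C(\C)CC/C=C(\C)CCC=C(C)C)N1[C@H](Cc2ccccc2)COC1=O | intermediate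
7 | prenyl bromide (1-bromo-3-methylbut-2-ene) | CC(C)=CCBr | starting material
8 | (4R)-4-benzyl-3-[(2R,6E)-7,11-dimethyl-3-methylidene-2-(3-methylbut-2-en-1-yl)dodeca-6,10-dienoyl]-1,3-oxazolidin-2-one | O=C([C@H](CC=C(C)C)C(=C)CC/C=C(\C)CCC=C(C)C)N1[C@H](Cc2ccccc2)COC1=O | intermediate
9 | (2R,6E)-7,11-dimethyl-3-methylidene-2-(3-methylbut-2-en-1-yl)dodeca-6,10-dien-1-ol | OC[C@H](CC=C(C)C)C(=C)CC/C=C(\C)CCC=C(C)C | intermediate
10 | 2,2,6-trimethyl-4H-1,3-dioxin-4-one | CC1=CC(=O)OC(C)(C)O1 | starting material
11 | acetyl chloride | CC(Cl)=O | starting material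
12 | 2,2-dimethyl-6-(2-oxopropyl)-4H-1,3-dioxin-4-one | CC(=O)CC1=CC(=O)OC(C)(C)O1 | intermediate
13 | (2R,6E)-7,11-dimethyl-3-methylidene-2-(3-methylbut-2-en-1-yl)dodeca-6,10-dien-1-yl trifluoromethanesulfonate | O=S(=O)(OC[C@H](CC=C(C)C)C(=C)CC/C=C(\C)CCC=C(C)C)C(F)(F)F | intermediate
14 | 6-[(5R,9E)-10,14-dimethyl-6-methylidene-5-(3-methylbut-2-en-1-yl)-2-oxopentadeca-9,13-dien-1-yl]-2,2-dimethyl-4H-1,3-dioxin-4-one | CC1(C)OC(=O)C=C(CC(=O)CC[C@H](CC=C(C)C)C(=C)CC/C=C(\C)CCC=C(C)C)O1 | intermediate
15 | (R)-2-methylbutanoic acid | CC[C@@H](C)C(=O)O | starting material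
16 | (R)-2-methylbutanoyl chloride | CC[C@@H](C)C(Cl)=O | intermediate
17 | 2,2-dimethyl-6-[(3R,9R,13E)-3,14,18-trimethyl-10-methylidene-9-(3-methylbut-2-en-1-yl)-4,6-dioxononadeca-13,17-dien-5-yl]-4H-1,3-dioxin-4-one (side-chain C5, the future C1, is enolised and has no fixed configuration) | CC[C@@H](C)C(=O)C(C(=O)CC[C@H](CC=C(C)C)C(=C)CC/C=C(\C)CCC=C(C)C)C1=CC(=O)OC(C)(C)O1 | intermediate
18 | 6-{(1R,2R,3R)-2-[(3E)-4,8-dimethylnona-3,7-dien-1-yl]-2-methyl-3-(3-methylbut-2-en-1-yl)-1-[(2R)-2-methylbutanoyl]-6-oxocyclohexyl}-2,2-dimethyl-4H-1,3-dioxin-4-one | CC[C@@H](C)C(=O)[C@]1(C2=CC(=O)OC(C)(C)O2)C(=O)CC[C@H](CC=C(C)C)[C@@]1(C)CC/C=C(\C)CCC=C(C)C | intermediate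
19 | 3-{(1R,2R,3R)-2-[(3E)-4,8-dimethylnona-3,7-dien-1-yl]-2-methyl-3-(3-methylbut-2-en-1-yl)-1-[(2R)-2-methylbutanoyl]-6-oxocyclohexyl}-3-oxoprop-1-en-1-one (acylketene) | CC[C@@H](C)C(=O)[C@]1(C(=O)C=C=O)C(=O)CC[C@H](CC=C(C)C)[C@@]1(C)CC/C=C(\C)CCC=C(C)C | intermediate
20 | (1R,5R,7S,8R)-8-[(3E)-4,8-dimethylnona-3,7-dien-1-yl]-4-hydroxy-8-methyl-7-(3-methylbut-2-en-1-yl)-1-[(2R)-2-methylbutanoyl]bicyclo[3.3.1]non-3-ene-2,9-dione | CC[C@@H](C)C(=O)[C@@]12C(=O)C=C(O)[C@@H](C[C@H](CC=C(C)C)[C@@]1(C)CC/C=C(\C)CCC=C(C)C)C2=O | target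

**Step count and risks**

Total steps: 9. Longest linear sequence: 8 steps (1 → 2 → 3 → 6 → 8 → 9 → 14 → 17 → 20; step 6 runs in parallel).

The three steps most likely to fail:

Step 9. The gold step must join a fully substituted triacyl carbon to a disubstituted alkene carbon (two adjacent quaternary centres). The correct face at C1 rests on the C9/C10 enol chelate keeping the dioxinone on the C5 side. On heating, the acylketene could also be taken by the enol of the C10 ketone, which would additionally erode the acyl α-stereocentre. Fallback, setting out from 17 and coming back at 18: replace the π-acid hydroalkylation by an electrophile-induced carbocyclisation and remove the halogen afterwards. N-Iodosuccinimide in CH2Cl2 at −20 °C forms the iodonium ion of the methylene group, which C1 opens through the same chair to give the iodomethyl cyclohexanone F1. Then (Me3Si)3SiH with catalytic PhSH and Et3B/air in toluene at room temperature replaces iodine by hydrogen; hydrogen transfer from the thiol is faster than cyclisation of the neopentyl radical onto the side-chain alkenes. This gives 18, which is isolated and heated in toluene at 110 °C with 2,6-lutidine as in the second half of step 9 to reach 20.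

Step 7. The triflate is β-branched, the lutidinium salt carried over destroys part of the dianion, and a homoallylic triflate can ionise before it is alkylated. Fallback, setting out from 9 (through 13) and 10 and coming back at 14: build the C9 ketone by acylation instead of dianion alkylation. Triflate 13 is displaced by the lithium enolate of N-methoxy-N-methylacetamide (LiN(i-Pr)2, THF, −78 °C) to give the Weinreb amide (4R,8E)-N-methoxy-N,9,13-trimethyl-5-methylidene-4-(3-methylbut-2-en-1-yl)tetradeca-8,12-dienamide F2. The lithium dienolate of dioxinone 10 (LiN(SiMe3)2, THF, −78 °C) is then acylated by F2 at its γ-carbon to give 14.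

Step 8. The C1 methylene of 14 is only a vinylogous β-keto ester, so soft enolisation may be slow; O-acylation and ketene formation from 16 (loss of the acyl stereocentre) compete. Fallback, setting out from 12 (with 16 and 13) and coming back at 17: reverse the order of the two bond formations. The small, unhindered keto-dioxinone 12 is C-acylated with 16 (MgCl2, pyridine, CH2Cl2, 0 °C) to give 2,2-dimethyl-6-[(5R)-5-methyl-2,4-dioxoheptan-3-yl]-4H-1,3-dioxin-4-one F3. Its dianion (LiN(i-Pr)2, 2.2 equiv, THF/DMPU, −78 °C) is then alkylated at the acetyl methyl group with triflate 13 to give 17.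

**Further compounds**
F1 | step 9 | 6-{(1R,2S,3R)-2-[(3E)-4,8-dimethylnona-3,7-dien-1-yl]-2-(iodomethyl)-3-(3-methylbut-2-en-1-yl)-1-[(2R)-2-methylbutanoyl]-6-oxocyclohexyl}-2,2-dimethyl-4H-1,3-dioxin-4-one (same spatial arrangement as 18, CH2I in place of the C8 methyl) | CC[C@@H](C)C(=O)[C@]1(C2=CC(=O)OC(C)(C)O2)C(=O)CC[C@H](CC=C(C)C)[C@@]1(CI)CC/C=C(\C)CCC=C(C)C
F2 | step 7 | (4R,8E)-N-methoxy-N,9,13-trimethyl-5-methylidene-4-(3-methylbut-2-en-1-yl)tetradeca-8,12-dienamide | CON(C)C(=O)CC[C@H](CC=C(C)C)C(=C)CC/C=C(\C)CCC=C(C)C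
F3 | step 8 | 2,2-dimethyl-6-[(5R)-5-methyl-2,4-dioxoheptan-3-yl]-4H-1,3-dioxin-4-one (C3 of the side chain enolised) | CC[C@@H](C)C(=O)C(C(C)=O)C1=CC(=O)OC(C)(C)O1
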